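**Plan**
- Cuts, in retrosynthetic order: the pyridone C3–carbonyl bond (aryllithium plus a C2 aldehyde); the propenyl C=C on C1 (Julia olefination); the C1=C2 alkene (back to a saturated cycloadduct); C1–C2 and C4a–C8a together (intramolecular Diels–Alder); then the enal and dienyl C=C bonds of the open chain, back to (S)-citronellal.
- Enabling feature: ring A is a cyclohexene (C3=C4, methyl on C4) fused trans at C4a–C8a to ring B. The C5–C8 bridge of ring B, with the C7 methyl, is a four-carbon tether between a C2=C3–C4=C4a diene and a C1=C8a dienophile.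
- Forward: the trienal chain is built on citronellal (steps 1–7); rings A and B close together in step 8; the adduct is dehydrogenated and its two side arms become propenyl and formyl (steps 9–15); the pyridine (steps 16–18) is joined last (steps 19–21).
- Stereochemistry: C7 comes from (S)-citronellal. C4a and C8a are set in the cycloaddition (endo transition state, chair-like tether, equatorial C7 methyl). The C1/C2 centres of the adduct are transient. The E alkenes come from SeO2 oxidation, stabilised ylides and the Julia reaction.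

Key step: step 8

Remark: locants follow the octahydronaphthalene core (C1 propenyl, C2 acyl, C4 and C7 methyl, C4a/C8a ring fusion); 33 is taken to rest as the open dienone as drawn, and (S)-citronellal of high enantiomeric purity is assumed, since its purity becomes that of 33.

**Route**

Step 1
Reactants: 1 (S)-citronellal
Product: 2 (S)-citronellal dimethyl acetal [(6S)-8,8-dimethoxy-2,6-dimethyloct-2-ene]
Conditions: HC(OMe)3, MeOH, pyridinium p-toluenesulfonate (cat.), rt
Reagents that add atoms: trimethyl orthoformate, COC(OC)OC; methanol, CO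
Why: Acid-catalysed acetalisation with the orthoformate as water scavenger masks the aldehyde for the oxidation and hydride steps under conditions mild enough to outrun the carbonyl-ene closure of citronellal, and the stereocentre is not touched.

Step 2
Reactants: 2 (S)-citronellal dimethyl acetal
Product: 3 (2E,6S)-8,8-dimethoxy-2,6-dimethyloct-2-en-1-ol
Conditions: SeO2 (0.3 equiv), t-BuOOH (anhydrous, in decane), CH2Cl2, 0 °C → rt
Reagents that add atoms: selenium dioxide, O=[Se]=O; tert-butyl hydroperoxide, CC(C)(C)OO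
Why: Riley allylic oxidation in its catalytic form (ene reaction, then [2,3]-sigmatropic shift) attacks the methyl group trans to the chain and should give the (E)-allylic alcohol; any enal from over-oxidation is the intermediate of step 3 and is carried along.

Step 3
Reactants: 3 (2E,6S)-8,8-dimethoxy-2,6-dimethyloct-2-en-1-ol; 4 ethyl (triphenylphosphoranylidene)acetate
Product: 6 ethyl (2E,4E,8S)-10,10-dimethoxy-4,8-dimethyldeca-2,4-dienoate, via enal 5 (not isolated)
Conditions: MnO2 (excess), CH2Cl2, rt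
Reagents that add atoms: none
Why: Tandem allylic oxidation–Wittig olefination: MnO2 forms the (E)-enal 5, which the ester-stabilised ylide traps as it forms, and such ylides give the new disubstituted alkene with E geometry.

Step 4
Reactants: 6 ethyl (2E,4E,8S)-10,10-dimethoxy-4,8-dimethyldeca-2,4-dienoate
Product: 7 (2E,4E,8S)-10,10-dimethoxy-4,8-dimethyldeca-2,4-dien-1-ol
Conditions: i-Bu2AlH (2.5 equiv), CH2Cl2, –78 °C
Reagents that add atoms: none
Why: Hydride reduction of the conjugated ester by 1,2-addition should give the dienyl alcohol at low temperature without touching the diene or the dimethyl acetal.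

Step 5
Reactants: 7 (2E,4E,8S)-10,10-dimethoxy-4,8-dimethyldeca-2,4-dien-1-ol
Product: 8 tert-butyl{[(2E,4E,8S)-10,10-dimethoxy-4,8-dimethyldeca-2,4-dien-1-yl]oxy}diphenylsilane
Conditions: t-BuPh2SiCl, imidazole, CH2Cl2, 0 °C → rt
Reagents that add atoms: tert-butyl(chloro)diphenylsilane, CC(C)(C)[Si](Cl)(c1ccccc1)c1ccccc1
Why: Standard silylation of a primary alcohol; the tert-butyldiphenylsilyl ether is chosen because it should outlast the aqueous acid of step 6 and the chloroaluminium Lewis acid of step 8.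

Step 6
Reactants: 8 tert-butyl{[(2E,4E,8S)-10,10-dimethoxy-4,8-dimethyldeca-2,4-dien-1-yl]oxy}diphenylsilane
Product: 9 (3S,6E,8E)-10-[(tert-butyldiphenylsilyl)oxy]-3,7-dimethyldeca-6,8-dienal
Conditions: pyridinium p-toluenesulfonate (cat.), acetone/H2O, 50 °C
Reagents that add atoms: water, O
Why: Mild acid hydrolysis of a dimethyl acetal is much faster than cleavage of the silyl ether or ionisation of the dienyl ether and frees the aldehyde.

Step 7
Reactants: 9 (3S,6E,8E)-10-[(tert-butyldiphenylsilyl)oxy]-3,7-dimethyldeca-6,8-dienal; 10 (triphenylphosphoranylidene)acetaldehyde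
Product: 11 (2E,5S,8E,10E)-12-[(tert-butyldiphenylsilyl)oxy]-5,9-dimethyldodeca-2,8,10-trienal
Conditions: toluene, 70 °C
Reagents that add atoms: none
Why: Wittig formyl-olefination with the stabilised ylide should give the (E)-enal; the conjugated product reacts with the ylide more slowly than the saturated aldehyde, and the moderate temperature holds back the uncatalysed cycloaddition.

Step 8
Reactants: 11 (2E,5S,8E,10E)-12-[(tert-butyldiphenylsilyl)oxy]-5,9-dimethyldodeca-2,8,10-trienal
Product: 12 (1R,2S,4aS,7S,8aS)-2-{[(tert-butyldiphenylsilyl)oxy]methyl}-4,7-dimethyl-1,2,4a,5,6,7,8,8a-octahydronaphthalene-1-carbaldehyde (trans ring fusion, formyl and silyloxymethyl groups cis)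
Conditions: Me2AlCl (1.1 equiv), CH2Cl2, –78 → –20 °C
Reagents that add atoms: none
Why: Me2AlCl binds the aldehyde oxygen and lowers the enal LUMO, so the electron-rich (8E,10E)-diene should add in a concerted, asynchronous [4+2] at low temperature; the closest known reaction type is the Lewis acid-promoted type 1 intramolecular Diels–Alder reaction of (2E,8E,10E)-trienals to trans-fused octahydronaphthalenes. Ring A closes as the cyclohexene of the cycloaddition (bonds C1–C2 and C4a–C8a, new C3=C4), and ring B closes in the fused mode as the six-membered ring through the four-carbon tether when C4a–C8a forms. C1 and C2 follow from the E geometry of both reacting termini and the endo position of the complexed formyl group, which places CHO and CH2OSi cis. C4a and C8a become trans because, with an (E)-dienophile, the endo transition state holds the tether anti across the forming ring fusion. Their absolute sense is fixed by the C7 methyl group inherited from citronellal, which stays equatorial on the chair-like tether and so selects one diene face. The step needs endo over exo and one π-face over the other; the Lewis acid raises the endo preference and the single equatorial methyl group supplies the facial bias.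

Step 9
Reactants: 12 (1R,2S,4aS,7S,8aS)-2-{[(tert-butyldiphenylsilyl)oxy]methyl}-4,7-dimethyl-1,2,4a,5,6,7,8,8a-octahydronaphthalene-1-carbaldehyde
Product: 14 (1S,2R,4aS,7S,8aS)-2-{[(tert-butyldiphenylsilyl)oxy]methyl}-4,7-dimethyl-1-(phenylselanyl)-1,2,4a,5,6,7,8,8a-octahydronaphthalene-1-carbaldehyde, via silyl enol ether 13 (not isolated)
Conditions: Me3SiOTf, Et3N, CH2Cl2, 0 °C; then PhSeCl, –78 °C
Reagents that add atoms: benzeneselenenyl chloride, Cl[Se]c1ccccc1; trimethylsilyl triflate (silyl group held only by 13), C[Si](C)(C)OS(=O)(=O)C(F)(F)F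
Why: α-Selenenylation through the silyl enol ether, which is far more nucleophilic than the C3=C4 alkene, should deliver selenium to C1 from the face opposite the pseudoaxial C2 silyloxymethyl group, so the new quaternary centre carries selenium cis to H-2 and trans to H-8a.

Step 10
Reactants: 14 (1S,2R,4aS,7S,8aS)-2-{[(tert-butyldiphenylsilyl)oxy]methyl}-4,7-dimethyl-1-(phenylselanyl)-1,2,4a,5,6,7,8,8a-octahydronaphthalene-1-carbaldehyde
Product: 16 (4aS,7S,8aS)-2-{[(tert-butyldiphenylsilyl)oxy]methyl}-4,7-dimethyl-4a,5,6,7,8,8a-hexahydronaphthalene-1-carbaldehyde, via selenoxide 15 (not isolated)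
Conditions: NaIO4, NaHCO3, THF/MeOH/H2O, 0 °C → rt
Reagents that add atoms: sodium periodate (oxygen held only by 15), [Na+].[O-]I(=O)(=O)=O
Why: Selenoxide syn-elimination can reach only the cis-disposed allylic H-2, so the C1=C2 bond should form in conjugation with C3=C4 while C8a is left alone, and the transient C1 and C2 centres disappear.

Step 11
Reactants: 17 1,3-benzothiazole-2-thiol; 18 iodoethane
Product: 19 2-(ethylsulfanyl)-1,3-benzothiazole
Conditions: K2CO3, acetone, rt
Reagents that add atoms: none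
Why: SN2 alkylation of the thiolate by a soft alkyl iodide is selective for sulfur.

Step 12
Reactants: 19 2-(ethylsulfanyl)-1,3-benzothiazole
Product: 20 2-(ethylsulfonyl)-1,3-benzothiazole
Conditions: m-CPBA (2.2 equiv), CH2Cl2, 0 °C → rt
Reagents that add atoms: m-chloroperbenzoic acid, OOC(=O)c1cccc(Cl)c1
Why: Peracid oxidation of a sulfide to the sulfone, with the electron-poor ring nitrogen not competing.

Step 13
Reactants: 16 (4aS,7S,8aS)-2-{[(tert-butyldiphenylsilyl)oxy]methyl}-4,7-dimethyl-4a,5,6,7,8,8a-hexahydronaphthalene-1-carbaldehyde; 20 2-(ethylsulfonyl)-1,3-benzothiazole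
Product: 22 tert-butyl({(4aS,7S,8aS)-4,7-dimethyl-1-[(1E)-prop-1-en-1-yl]-4a,5,6,7,8,8a-hexahydronaphthalen-2-yl}methoxy)diphenylsilane, via lithiated sulfone 21 (not isolated)
Conditions: LiN(SiMe3)2 added to 16 + 20, THF, –78 °C → rt
Reagents that add atoms: lithium bis(trimethylsilyl)amide (lithium held only by 21), [Li+].C[Si](C)(C)[N-][Si](C)(C)C
Why: Modified Julia olefination (addition of 21 to the aldehyde, Smiles rearrangement, loss of SO2) should give the (E)-propenyl group, since alkyl benzothiazolyl sulfones are known to give E alkenes with conjugated aldehydes, and 16 has no α-hydrogen to lose.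

Step 14
Reactants: 22 tert-butyl({(4aS,7S,8aS)-4,7-dimethyl-1-[(1E)-prop-1-en-1-yl]-4a,5,6,7,8,8a-hexahydronaphthalen-2-yl}methoxy)diphenylsilane
Product: 23 {(4aS,7S,8aS)-4,7-dimethyl-1-[(1E)-prop-1-en-1-yl]-4a,5,6,7,8,8a-hexahydronaphthalen-2-yl}methanol
Conditions: Bu4NF, THF, 0 °C → rt
Reagents that add atoms: none
Why: Fluoride cleavage of the silyl ether, driven by Si–F bond formation, leaves the triene untouched.

Step 15
Reactants: 23 {(4aS,7S,8aS)-4,7-dimethyl-1-[(1E)-prop-1-en-1-yl]-4a,5,6,7,8,8a-hexahydronaphthalen-2-yl}methanol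
Product: 24 (4aS,7S,8aS)-4,7-dimethyl-1-[(1E)-prop-1-en-1-yl]-4a,5,6,7,8,8a-hexahydronaphthalene-2-carbaldehyde
Conditions: MnO2, CH2Cl2, rt
Reagents that add atoms: none
Why: MnO2 oxidises the allylic primary alcohol selectively to the aldehyde without over-oxidation or isomerisation of the triene.

Step 16
Reactants: 25 5-bromo-2,4-dimethoxypyridine; 26 (4-methoxyphenyl)boronic acid
Product: 27 2,4-dimethoxy-5-(4-methoxyphenyl)pyridine
Conditions: Pd(PPh3)4 (cat.), K2CO3, 1,4-dioxane/H2O, 90 °C
Reagents that add atoms: none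
Why: Suzuki–Miyaura coupling at the only C–Br bond: zerovalent palladium inserts, the boronate transmetalates and reductive elimination gives the biaryl.

Step 17
Reactants: 27 2,4-dimethoxy-5-(4-methoxyphenyl)pyridine
Product: 28 4-hydroxy-5-(4-hydroxyphenyl)pyridin-2(1H)-one
Conditions: 48% aq. HBr, AcOH, reflux
Reagents that add atoms: none
Why: Exhaustive ether cleavage (bromide attack on the protonated methyl ethers) exchanges the methyl groups, which could not be removed at the end beside the triene, for free hydroxyls at a stage with no sensitive functionality.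

Step 18
Reactants: 28 4-hydroxy-5-(4-hydroxyphenyl)pyridin-2(1H)-one
Product: 29 2,4-bis(methoxymethoxy)-5-[4-(methoxymethoxy)phenyl]pyridine
Conditions: MeOCH2Cl, Ag2CO3, toluene, rt, dark
Reagents that add atoms: chloromethyl methyl ether, COCCl
Why: Silver-salt alkylation of a 2-pyridone goes to oxygen in non-polar medium (the selectivity known from O-glycosylation of silver pyridonates with α-halo ethers); the 4-hydroxyl and the phenol follow, giving acetal groups that direct lithiation and later fall to mild acid.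

Step 19
Reactants: 29 2,4-bis(methoxymethoxy)-5-[4-(methoxymethoxy)phenyl]pyridine; 24 (4aS,7S,8aS)-4,7-dimethyl-1-[(1E)-prop-1-en-1-yl]-4a,5,6,7,8,8a-hexahydronaphthalene-2-carbaldehyde
Product: 31 {2,4-bis(methoxymethoxy)-5-[4-(methoxymethoxy)phenyl]pyridin-3-yl}{(4aS,7S,8aS)-4,7-dimethyl-1-[(1E)-prop-1-en-1-yl]-4a,5,6,7,8,8a-hexahydronaphthalen-2-yl}methanol (both carbinol epimers), via 3-lithiopyridine 30 (not isolated)
Conditions: n-BuLi, THF, –78 °C; then 24, –78 → 0 °C
Reagents that add atoms: n-butyllithium (lithium held only by 30), [Li]CCCC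
Why: Directed ortho-metalation at the one position flanked by two methoxymethoxy groups (pyridine C3) gives 30, which should add 1,2 to the aldehyde; the carbinol centre forms without control and is removed in step 20.

Step 20
Reactants: 31 the carbinol of step 19
Product: 32 {2,4-bis(methoxymethoxy)-5-[4-(methoxymethoxy)phenyl]pyridin-3-yl}{(4aS,7S,8aS)-4,7-dimethyl-1-[(1E)-prop-1-en-1-yl]-4a,5,6,7,8,8a-hexahydronaphthalen-2-yl}methanone
Conditions: Dess–Martin periodinane, NaHCO3, CH2Cl2, 0 °C → rt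
Reagents that add atoms: none
Why: Dess–Martin oxidation of the hindered, doubly activated secondary alcohol gives the ketone under buffered conditions that spare the triene and the acetals.

Step 21
Reactants: 32 the ketone of step 20
Product: 33 ilicicolin J, 4-hydroxy-5-(4-hydroxyphenyl)-3-{(4aS,7S,8aS)-4,7-dimethyl-1-[(1E)-prop-1-en-1-yl]-4a,5,6,7,8,8a-hexahydronaphthalene-2-carbonyl}pyridin-2(1H)-one
Conditions: HCl (aq., cat.), MeOH/THF, rt → 40 °C
Reagents that add atoms: none
Why: Acid-catalysed transacetalisation of the three methoxymethyl ethers to dimethoxymethane frees the 4-hydroxy-2-pyridone and the phenol, the pyridyl acetals going first and the aryl ether last, and no stereocentre is affected.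

**Compound list**

1 | (S)-citronellal, (3S)-3,7-dimethyloct-6-enal | C[C@@H](CCC=C(C)C)CC=O | starting material
2 | (S)-citronellal dimethyl acetal, (6S)-8,8-dimethoxy-2,6-dimethyloct-2-ene | C[C@@H](CCC=C(C)C)CC(OC)OC | intermediate
3 | (2E,6S)-8,8-dimethoxy-2,6-dimethyloct-2-en-1-ol | C[C@@H](CC/C=C(\C)CO)CC(OC)OC | intermediate
4 | ethyl (triphenylphosphoranylidene)acetate | CCOC(=O)C=P(c1ccccc1)(c1ccccc1)c1ccccc1 | starting material
5 | (2E,6S)-8,8-dimethoxy-2,6-dimethyloct-2-enal | C[C@@H](CC/C=C(\C)C=O)CC(OC)OC | intermediate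
6 | ethyl (2E,4E,8S)-10,10-dimethoxy-4,8-dimethyldeca-2,4-dienoate | C[C@@H](CC/C=C(C)/C=C/C(=O)OCC)CC(OC)OC | intermediate
7 | (2E,4E,8S)-10,10-dimethoxy-4,8-dimethyldeca-2,4-dien-1-ol | C[C@@H](CC/C=C(C)/C=C/CO)CC(OC)OC | intermediate
8 | tert-butyl{[(2E,4E,8S)-10,10-dimethoxy-4,8-dimethyldeca-2,4-dien-1-yl]oxy}diphenylsilane | C[C@@H](CC/C=C(C)/C=C/CO[Si](c1ccccc1)(c1ccccc1)C(C)(C)C)CC(OC)OC | intermediate
9 | (3S,6E,8E)-10-[(tert-butyldiphenylsilyl)oxy]-3,7-dimethyldeca-6,8-dienal | C[C@@H](CC/C=C(C)/C=C/CO[Si](c1ccccc1)(c1ccccc1)C(C)(C)C)CC=O | intermediate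
10 | (triphenylphosphoranylidene)acetaldehyde | O=CC=P(c1ccccc1)(c1ccccc1)c1ccccc1 | starting material
11 | (2E,5S,8E,10E)-12-[(tert-butyldiphenylsilyl)oxy]-5,9-dimethyldodeca-2,8,10-trienal | O=C/C=C/C[C@@H](C)CC/C=C(C)/C=C/CO[Si](c1ccccc1)(c1ccccc1)C(C)(C)C | intermediate
12 | (1R,2S,4aS,7S,8aS)-2-{[(tert-butyldiphenylsilyl)oxy]methyl}-4,7-dimethyl-1,2,4a,5,6,7,8,8a-octahydronaphthalene-1-carbaldehyde | O=C[C@H]1[C@@H](CO[Si](c2ccccc2)(c2ccccc2)C(C)(C)C)C=C(C)[C@H]2CC[C@H](C)C[C@H]12 | intermediate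
13 | tert-butyl{[(2S,4aS,7S,8aS)-4,7-dimethyl-1-{[(trimethylsilyl)oxy]methylidene}-1,2,4a,5,6,7,8,8a-octahydronaphthalen-2-yl]methoxy}diphenylsilane (enol ether geometry not defined) | C[Si](C)(C)OC=C1[C@@H](CO[Si](c2ccccc2)(c2ccccc2)C(C)(C)C)C=C(C)[C@H]2CC[C@H](C)C[C@H]12 | intermediate
14 | (1S,2R,4aS,7S,8aS)-2-{[(tert-butyldiphenylsilyl)oxy]methyl}-4,7-dimethyl-1-(phenylselanyl)-1,2,4a,5,6,7,8,8a-octahydronaphthalene-1-carbaldehyde (selenium trans to the silyloxymethyl group) | O=C[C@@]1([Se]c2ccccc2)[C@@H](CO[Si](c2ccccc2)(c2ccccc2)C(C)(C)C)C=C(C)[C@H]2CC[C@H](C)C[C@H]12 | intermediate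
15 | selenoxide of 14, (1S,2R,4aS,7S,8aS)-2-{[(tert-butyldiphenylsilyl)oxy]methyl}-4,7-dimethyl-1-(phenylseleninyl)-1,2,4a,5,6,7,8,8a-octahydronaphthalene-1-carbaldehyde (selenium configuration not defined) | O=C[C@@]1([Se](=O)c2ccccc2)[C@@H](CO[Si](c2ccccc2)(c2ccccc2)C(C)(C)C)C=C(C)[C@H]2CC[C@H](C)C[C@H]12 | intermediate
16 | (4aS,7S,8aS)-2-{[(tert-butyldiphenylsilyl)oxy]methyl}-4,7-dimethyl-4a,5,6,7,8,8a-hexahydronaphthalene-1-carbaldehyde | O=CC1=C(CO[Si](c2ccccc2)(c2ccccc2)C(C)(C)C)C=C(C)[C@H]2CC[C@H](C)C[C@H]12 | intermediate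
17 | 1,3-benzothiazole-2-thiol | Sc1nc2ccccc2s1 | starting material
18 | iodoethane | CCI | starting material
19 | 2-(ethylsulfanyl)-1,3-benzothiazole | CCSc1nc2ccccc2s1 | intermediate
20 | 2-(ethylsulfonyl)-1,3-benzothiazole | CCS(=O)(=O)c1nc2ccccc2s1 | intermediate
21 | [1-(1,3-benzothiazol-2-ylsulfonyl)ethyl]lithium | [Li]C(C)S(=O)(=O)c1nc2ccccc2s1 | intermediate
22 | tert-butyl({(4aS,7S,8aS)-4,7-dimethyl-1-[(1E)-prop-1-en-1-yl]-4a,5,6,7,8,8a-hexahydronaphthalen-2-yl}methoxy)diphenylsilane | C/C=C/C1=C(CO[Si](c2ccccc2)(c2ccccc2)C(C)(C)C)C=C(C)[C@H]2CC[C@H](C)C[C@H]12 | intermediate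
23 | {(4aS,7S,8aS)-4,7-dimethyl-1-[(1E)-prop-1-en-1-yl]-4a,5,6,7,8,8a-hexahydronaphthalen-2-yl}methanol | C/C=C/C1=C(CO)C=C(C)[C@H]2CC[C@H](C)C[C@H]12 | intermediate
24 | (4aS,7S,8aS)-4,7-dimethyl-1-[(1E)-prop-1-en-1-yl]-4a,5,6,7,8,8a-hexahydronaphthalene-2-carbaldehyde | C/C=C/C1=C(C=O)C=C(C)[C@H]2CC[C@H](C)C[C@H]12 | intermediate
25 | 5-bromo-2,4-dimethoxypyridine | COc1cc(OC)c(Br)cn1 | starting material
26 | (4-methoxyphenyl)boronic acid | COc1ccc(cc1)B(O)O | starting material
27 | 2,4-dimethoxy-5-(4-methoxyphenyl)pyridine | COc1ccc(cc1)-c1cnc(OC)cc1OC | intermediate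
28 | 4-hydroxy-5-(4-hydroxyphenyl)pyridin-2(1H)-one | Oc1ccc(cc1)-c1c[nH]c(=O)cc1O | intermediate
29 | 2,4-bis(methoxymethoxy)-5-[4-(methoxymethoxy)phenyl]pyridine | COCOc1ccc(cc1)-c1cnc(OCOC)cc1OCOC | intermediate
30 | {2,4-bis(methoxymethoxy)-5-[4-(methoxymethoxy)phenyl]pyridin-3-yl}lithium | [Li]c1c(OCOC)ncc(-c2ccc(OCOC)cc2)c1OCOC | intermediate
31 | {2,4-bis(methoxymethoxy)-5-[4-(methoxymethoxy)phenyl]pyridin-3-yl}{(4aS,7S,8aS)-4,7-dimethyl-1-[(1E)-prop-1-en-1-yl]-4a,5,6,7,8,8a-hexahydronaphthalen-2-yl}methanol (carbinol centre not defined) | C/C=C/C1=C(C(O)c2c(OCOC)ncc(-c3ccc(OCOC)cc3)c2OCOC)C=C(C)[C@H]2CC[C@H](C)C[C@H]12 | intermediate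
32 | {2,4-bis(methoxymethoxy)-5-[4-(methoxymethoxy)phenyl]pyridin-3-yl}{(4aS,7S,8aS)-4,7-dimethyl-1-[(1E)-prop-1-en-1-yl]-4a,5,6,7,8,8a-hexahydronaphthalen-2-yl}methanone | C/C=C/C1=C(C(=O)c2c(OCOC)ncc(-c3ccc(OCOC)cc3)c2OCOC)C=C(C)[C@H]2CC[C@H](C)C[C@H]12 | intermediate
33 | ilicicolin J, 4-hydroxy-5-(4-hydroxyphenyl)-3-{(4aS,7S,8aS)-4,7-dimethyl-1-[(1E)-prop-1-en-1-yl]-4a,5,6,7,8,8a-hexahydronaphthalene-2-carbonyl}pyridin-2(1H)-one | C/C=C/C1=C(C(=O)c2c(O)c(-c3ccc(O)cc3)c[nH]c2=O)C=C(C)[C@H]2CC[C@H](C)C[C@H]12 | target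

**Step count and risks**

Total step count: 21. Longest linear sequence: 16 steps (1–10, 13–15, 19–21) from (S)-citronellal.

Step 9 (the consequence shows in step 10). The selenium electrophile may be delivered to the face of the enol ether that carries the C2 silyloxymethyl group, or be consumed by the C3=C4 alkene. Selenium would then sit cis to H-8a, and the syn-elimination would run into the ring fusion and erase C8a. The fallback sets out from 12. Silylation with t-BuMe2SiOTf and Et3N should give the silyl enol ether tert-butyl{[(2S,4aS,7S,8aS)-1-{[(tert-butyldimethylsilyl)oxy]methylidene}-4,7-dimethyl-1,2,4a,5,6,7,8,8a-octahydronaphthalen-2-yl]methoxy}diphenylsilane F1, which is isolated and dehydrogenated by Saegusa–Ito oxidation with Pd(OAc)2 in MeCN. The palladium enolate can change faces through its oxygen-bound form, so β-hydride loss should be governed by the weaker allylic C2–H bond and give the conjugated dienal. The fallback comes back to the route at 16.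

Step 19. Carbonyl addition may be slow or incomplete because the cis-dienal 24 can rest as its 2H-pyran valence isomer at low temperature (oxa-6π closure), and because the doubly ortho-substituted aryllithium may instead remove the γ-proton at C8a and scramble the ring fusion. The fallback sets out from 24. Pinnick oxidation (NaClO2, NaH2PO4, 2-methylbut-2-ene, t-BuOH/H2O) should give (4aS,7S,8aS)-4,7-dimethyl-1-[(1E)-prop-1-en-1-yl]-4a,5,6,7,8,8a-hexahydronaphthalene-2-carboxylic acid F2. Carbodiimide coupling with N,O-dimethylhydroxylamine hydrochloride (EDC, i-Pr2NEt, CH2Cl2) should give the Weinreb amide (4aS,7S,8aS)-N-methoxy-N,4,7-trimethyl-1-[(1E)-prop-1-en-1-yl]-4a,5,6,7,8,8a-hexahydronaphthalene-2-carboxamide F3. Acyl substitution on F3 by the lithiopyridine 30 (Weinreb ketone synthesis, no over-addition through the chelated tetrahedral intermediate) should give the ketone directly. The amide cannot close to a pyran and is less γ-acidic than the aldehyde. The fallback comes back at 32 and makes step 20 unnecessary.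

Step 21. Acid may degrade the trienone (shift of the ring diene, oxa-6π closure followed by ionisation, or epimerisation at C8a through the dienol) before the least labile, phenolic acetal has gone. The fallback sets out from 28 and replaces acid-labile by fluoride-labile groups. Silver-salt alkylation with 2-(trimethylsilyl)ethoxymethyl chloride and Ag2CO3 should give 2,4-bis{[2-(trimethylsilyl)ethoxy]methoxy}-5-(4-{[2-(trimethylsilyl)ethoxy]methoxy}phenyl)pyridine F4. n-BuLi should convert it into its 3-lithio derivative (2,4-bis{[2-(trimethylsilyl)ethoxy]methoxy}-5-(4-{[2-(trimethylsilyl)ethoxy]methoxy}phenyl)pyridin-3-yl)lithium F5, which adds to 24 to give the carbinol (2,4-bis{[2-(trimethylsilyl)ethoxy]methoxy}-5-(4-{[2-(trimethylsilyl)ethoxy]methoxy}phenyl)pyridin-3-yl){(4aS,7S,8aS)-4,7-dimethyl-1-[(1E)-prop-1-en-1-yl]-4a,5,6,7,8,8a-hexahydronaphthalen-2-yl}methanol F6. Dess–Martin oxidation should give the corresponding ketone (2,4-bis{[2-(trimethylsilyl)ethoxy]methoxy}-5-(4-{[2-(trimethylsilyl)ethoxy]methoxy}phenyl)pyridin-3-yl){(4aS,7S,8aS)-4,7-dimethyl-1-[(1E)-prop-1-en-1-yl]-4a,5,6,7,8,8a-hexahydronaphthalen-2-yl}methanone F7. Bu4NF in THF/DMPU with gentle warming should then remove all three groups by fluoride-triggered fragmentation under non-acidic conditions. The fallback comes back at 33.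

Further compounds
F1 | step 9 | tert-butyl{[(2S,4aS,7S,8aS)-1-{[(tert-butyldimethylsilyl)oxy]methylidene}-4,7-dimethyl-1,2,4a,5,6,7,8,8a-octahydronaphthalen-2-yl]methoxy}diphenylsilane | CC(C)(C)[Si](C)(C)OC=C1[C@@H](CO[Si](c2ccccc2)(c2ccccc2)C(C)(C)C)C=C(C)[C@H]2CC[C@H](C)C[C@H]12
F2 | step 19 | (4aS,7S,8aS)-4,7-dimethyl-1-[(1E)-prop-1-en-1-yl]-4a,5,6,7,8,8a-hexahydronaphthalene-2-carboxylic acid | C/C=C/C1=C(C(=O)O)C=C(C)[C@H]2CC[C@H](C)C[C@H]12
F3 | step 19 | (4aS,7S,8aS)-N-methoxy-N,4,7-trimethyl-1-[(1E)-prop-1-en-1-yl]-4a,5,6,7,8,8a-hexahydronaphthalene-2-carboxamide | C/C=C/C1=C(C(=O)N(C)OC)C=C(C)[C@H]2CC[C@H](C)C[C@H]12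
F4 | step 21 | 2,4-bis{[2-(trimethylsilyl)ethoxy]methoxy}-5-(4-{[2-(trimethylsilyl)ethoxy]methoxy}phenyl)pyridine | C[Si](C)(C)CCOCOc1ccc(cc1)-c1cnc(OCOCC[Si](C)(C)C)cc1OCOCC[Si](C)(C)C
F5 | step 21 | (2,4-bis{[2-(trimethylsilyl)ethoxy]methoxy}-5-(4-{[2-(trimethylsilyl)ethoxy]methoxy}phenyl)pyridin-3-yl)lithium | [Li]c1c(OCOCC[Si](C)(C)C)ncc(-c2ccc(OCOCC[Si](C)(C)C)cc2)c1OCOCC[Si](C)(C)C
F6 | step 21 | (2,4-bis{[2-(trimethylsilyl)ethoxy]methoxy}-5-(4-{[2-(trimethylsilyl)ethoxy]methoxy}phenyl)pyridin-3-yl){(4aS,7S,8aS)-4,7-dimethyl-1-[(1E)-prop-1-en-1-yl]-4a,5,6,7,8,8a-hexahydronaphthalen-2-yl}methanol | C/C=C/C1=C(C(O)c2c(OCOCC[Si](C)(C)C)ncc(-c3ccc(OCOCC[Si](C)(C)C)cc3)c2OCOCC[Si](C)(C)C)C=C(C)[C@H]2CC[C@H](C)C[C@H]12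
F7 | step 21 | (2,4-bis{[2-(trimethylsilyl)ethoxy]methoxy}-5-(4-{[2-(trimethylsilyl)ethoxy]methoxy}phenyl)pyridin-3-yl){(4aS,7S,8aS)-4,7-dimethyl-1-[(1E)-prop-1-en-1-yl]-4a,5,6,7,8,8a-hexahydronaphthalen-2-yl}methanone | C/C=C/C1=C(C(=O)c2c(OCOCC[Si](C)(C)C)ncc(-c3ccc(OCOCC[Si](C)(C)C)cc3)c2OCOCC[Si](C)(C)C)C=C(C)[C@H]2CC[C@H](C)C[C@H]12
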